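**Plan**
- Retrosynthesis cuts, in this order: the two ring B O–CH2OMe bonds; the ring A bonds C8–C8a and C4a–C5; the C3–C1' biaryl bond; then the aryl–boron and aryl–prenyl bonds of ring B.
- Enabling feature: ring A carries OH on C5 (peri to the C4 carbonyl) and OMe on C7 and is fused to the pyranone at C4a–C8a. The unit C5–C8 with its two oxygens is therefore what 1,3-dimethoxy-1-(trimethylsilyloxy)buta-1,3-diene leaves on an α-bromo enone C=C.
- Forward: ring B is made as a prenylated bis-MOM aryl boronate; ring C is bought as 4H-pyran-4-one, dibrominated and mono-arylated; ring A is then grown on ring C by cycloaddition–aromatisation; acid frees the two ring B phenols.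
- Stereochemistry: the target has no stereocentre and its only olefin is the prenyl double bond, which has no E/Z isomers; the stereocentres of the cycloadduct vanish on aromatisation.

Key step: step 7

Remark: the diene is written as its (1Z) isomer and the cycloadduct as one enantiomer of the racemate with undefined ketal carbon; neither geometry affects the achiral product.

Step 1
Reactants: 1 4,6-dibromobenzene-1,3-diol (4,6-dibromoresorcinol)
Product: 2 1,5-dibromo-2,4-bis(methoxymethoxy)benzene
Conditions: NaH (2.4 equiv), MOMCl (2.4 equiv), THF/DMF, 0 °C → rt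
Reagents that add atoms: chloromethyl methyl ether, COCCl
Why: Williamson etherification, in which the two phenoxides formed by NaH are alkylated at oxygen by the α-chloro ether while the aryl bromides stay untouched.

Step 2
Reactants: 2 1,5-dibromo-2,4-bis(methoxymethoxy)benzene; 3 1-bromo-3-methylbut-2-ene (prenyl bromide)
Product: 5 1-bromo-2,4-bis(methoxymethoxy)-5-(3-methylbut-2-enyl)benzene, via aryllithium 4 (not isolated)
Conditions: n-BuLi (1.0 equiv), THF, −78 °C; then 3 (1.3 equiv), −78 → 0 °C
Reagents that add atoms: none
Why: Bromine–lithium exchange should stop after one of the two equivalent C–Br bonds because the ortho-alkoxy aryllithium resists a second exchange at −78 °C, and the aryllithium is then alkylated by SN2 displacement at the unhindered CH2 of the allylic bromide.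

Step 3
Reactants: 5 1-bromo-2,4-bis(methoxymethoxy)-5-(3-methylbut-2-enyl)benzene
Product: 8 2-[2,4-bis(methoxymethoxy)-5-(3-methylbut-2-enyl)phenyl]-4,4,5,5-tetramethyl-1,3,2-dioxaborolane, via aryllithium 6 (not isolated), via lithium borate complex 7 (not isolated)
Conditions: n-BuLi (1.1 equiv), THF, −78 °C; iPrOBpin (1.3 equiv), −78 °C → rt; H2O
Reagents that add atoms: 2-isopropoxy-4,4,5,5-tetramethyl-1,3,2-dioxaborolane, CC(C)OB1OC(C)(C)C(C)(C)O1
Why: Lithiation–borylation, in which bromine–lithium exchange outruns deprotonation of the benzylic–allylic CH2 at −78 °C and the aryllithium adds to the borate ester to give an ate complex that loses isopropoxide.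

Step 4
Reactants: 9 4H-pyran-4-one
Product: 11 3,5-dibromo-4H-pyran-4-one, via 3-bromo-4H-pyran-4-one 10 (not isolated)
Conditions: Br2 (2.2 equiv), CH2Cl2, 0 °C → rt; then Et3N (2.5 equiv), 0 °C
Reagents that add atoms: bromine, BrBr
Why: Electrophilic α-bromination of a vinylogous ester, in which bromine attacks C3 and then C5 and loss of HBr (completed by Et3N) restores the pyranone each time, as in the usual preparation of α-bromo enones.

Step 5
Reactants: 11 3,5-dibromo-4H-pyran-4-one; 8 2-[2,4-bis(methoxymethoxy)-5-(3-methylbut-2-enyl)phenyl]-4,4,5,5-tetramethyl-1,3,2-dioxaborolane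
Product: 12 3-[2,4-bis(methoxymethoxy)-5-(3-methylbut-2-enyl)phenyl]-5-bromo-4H-pyran-4-one
Conditions: Pd(PPh3)4 (5 mol %), K2CO3 (2 equiv), DME/H2O (4:1), 70 °C; 11 in threefold excess, 8 added slowly
Reagents that add atoms: none
Why: Suzuki–Miyaura coupling at a C(sp2)–Br bond α to the carbonyl, as practised with 3-halochromones, with the excess of symmetrical dibromide and slow boronate addition holding the reaction at mono-arylation and unreacted 11 being recovered.

Step 6
Reactants: 13 methyl (E)-3-methoxybut-2-enoate
Product: 15 (1Z)-1,3-dimethoxy-1-(trimethylsilyloxy)buta-1,3-diene, via lithium dienolate 14 (not isolated)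
Conditions: LiN(iPr)2 (1.1 equiv), THF, −78 °C; Me3SiCl (1.2 equiv), −78 °C → rt; non-aqueous work-up, distillation
Reagents that add atoms: chlorotrimethylsilane, C[Si](C)(C)Cl
Why: Kinetic γ-deprotonation of the β-methoxy enoate and O-silylation of the extended enolate, the standard preparation of this silyl ketene acetal diene.

Step 7
Reactants: 12 3-[2,4-bis(methoxymethoxy)-5-(3-methylbut-2-enyl)phenyl]-5-bromo-4H-pyran-4-one; 15 (1Z)-1,3-dimethoxy-1-(trimethylsilyloxy)buta-1,3-diene
Product: 18 3-[2,4-bis(methoxymethoxy)-5-(3-methylbut-2-enyl)phenyl]-5-hydroxy-7-methoxy-4H-chromen-4-one, via cis-fused bromo ketal cycloadduct 16 (not isolated), via aryl trimethylsilyl ether 17 (not isolated)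
Conditions: 15 (3 equiv, in portions), iPr2NEt (2 equiv), PhMe (1 M), 100 °C, sealed tube; then MeOH, rt
Reagents that add atoms: none
Why: Proposed new method: the CH2 terminus of the diene, its most nucleophilic carbon, should bond to C6 of the pyranone (β to the carbonyl, next to the ring oxygen; the future C8a) while the ketene acetal carbon bonds to the brominated C5 (the future C4a), either in one asynchronous [4+2] event or as a vinylogous Mukaiyama–Michael addition followed by 6-(enolexo)-exo-trig closure of the α-bromo enolate onto the oxocarbenium ion, giving the cis-fused adduct 16. The closest known reaction types are the regiocontrolled cycloadditions of this diene with bromo- and chloroquinones and the Diels–Alder reactions of chromones carrying an electron-withdrawing group on C3 with 1-alkoxy-3-silyloxy dienes, but a plain 3-bromo-4-pyranone has not been shown to act as the dienophile. Ring A thus closes as a six-membered carbocycle by [4+2] annulation (C8–C8a and C4a–C5) and then aromatises: 1,4-loss of methanol from the mixed ketal gives a cyclohexadiene, amine-assisted loss of HBr across C4a–C8a is driven by formation of the benzene ring, and methanolysis of the aryl silyl ether 17 frees the C5 phenol, which adds up to HBr and MeOSiMe3. No stereocentre survives, so the ring-fusion and ketal configurations of 16 are of no consequence. The step needs orientation and site selectivity: carbonyl and bromine polarise C5=C6 so that C6 is the electrophilic terminus, which places OH on C5 and OMe on C7, and the aryl-bearing C2=C3 bond is more hindered, lacks the halogen and could not aromatise, so it should stay out of the reaction.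

Step 8
Reactants: 18 3-[2,4-bis(methoxymethoxy)-5-(3-methylbut-2-enyl)phenyl]-5-hydroxy-7-methoxy-4H-chromen-4-one
Product: 19 5-hydroxy-3-[2,4-dihydroxy-5-(3-methylbut-2-enyl)phenyl]-7-methoxy-4H-chromen-4-one (isopoegin B)
Conditions: HCl (ca. 1 M in MeOH), 25–40 °C
Reagents that add atoms: none
Why: Acid-catalysed acetal solvolysis should remove both MOM groups under dilute acid at mild temperature, leaving the C7 methyl ether, the chromone and the prenyl olefin intact.

**Compound list**
1 | 4,6-dibromobenzene-1,3-diol (4,6-dibromoresorcinol) | Oc1cc(O)c(Br)cc1Br | starting material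
2 | 1,5-dibromo-2,4-bis(methoxymethoxy)benzene | COCOc1cc(OCOC)c(Br)cc1Br | intermediate
3 | 1-bromo-3-methylbut-2-ene (prenyl bromide) | CC(C)=CCBr | starting material
4 | [5-bromo-2,4-bis(methoxymethoxy)phenyl]lithium | [Li]c1cc(Br)c(OCOC)cc1OCOC | intermediate (not isolated)
5 | 1-bromo-2,4-bis(methoxymethoxy)-5-(3-methylbut-2-enyl)benzene | COCOc1cc(OCOC)c(CC=C(C)C)cc1Br | intermediate
6 | [2,4-bis(methoxymethoxy)-5-(3-methylbut-2-enyl)phenyl]lithium | [Li]c1cc(CC=C(C)C)c(OCOC)cc1OCOC | intermediate (not isolated)
7 | lithium [2,4-bis(methoxymethoxy)-5-(3-methylbut-2-enyl)phenyl](propan-2-yloxy)(pinacolato)borate | [Li+].CC(C)O[B-]1(OC(C)(C)C(C)(C)O1)c1cc(CC=C(C)C)c(OCOC)cc1OCOC | intermediate (not isolated)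
8 | 2-[2,4-bis(methoxymethoxy)-5-(3-methylbut-2-enyl)phenyl]-4,4,5,5-tetramethyl-1,3,2-dioxaborolane | CC1(C)OB(c2cc(CC=C(C)C)c(OCOC)cc2OCOC)OC1(C)C | intermediate
9 | 4H-pyran-4-one | O=c1ccocc1 | starting material
10 | 3-bromo-4H-pyran-4-one | O=c1ccocc1Br | intermediate (not isolated)
11 | 3,5-dibromo-4H-pyran-4-one | O=c1c(Br)cocc1Br | intermediate
12 | 3-[2,4-bis(methoxymethoxy)-5-(3-methylbut-2-enyl)phenyl]-5-bromo-4H-pyran-4-one | O=c1c(Br)cocc1-c1cc(CC=C(C)C)c(OCOC)cc1OCOC | intermediate
13 | methyl (E)-3-methoxybut-2-enoate | CO/C(C)=C/C(=O)OC | starting material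
14 | lithium 1,3-dimethoxybuta-1,3-dien-1-olate (O– cis to C3) | [Li+].C=C(OC)/C=C(/OC)[O-] | intermediate (not isolated)
15 | (1Z)-1,3-dimethoxy-1-(trimethylsilyloxy)buta-1,3-diene | C=C(OC)/C=C(/OC)O[Si](C)(C)C | intermediate
16 | cis-3-[2,4-bis(methoxymethoxy)-5-(3-methylbut-2-enyl)phenyl]-4a-bromo-5,7-dimethoxy-5-(trimethylsilyloxy)-4a,5,8,8a-tetrahydro-4H-chromen-4-one (racemic; Br on C4a and H on C8a on the same face; C5 undefined) | COC1=CC(OC)(O[Si](C)(C)C)[C@@]2(Br)C(=O)C(c3cc(CC=C(C)C)c(OCOC)cc3OCOC)=CO[C@H]2C1 | intermediate (not isolated)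
17 | 3-[2,4-bis(methoxymethoxy)-5-(3-methylbut-2-enyl)phenyl]-7-methoxy-5-(trimethylsilyloxy)-4H-chromen-4-one | COc1cc(O[Si](C)(C)C)c2c(=O)c(-c3cc(CC=C(C)C)c(OCOC)cc3OCOC)coc2c1 | intermediate (not isolated)
18 | 3-[2,4-bis(methoxymethoxy)-5-(3-methylbut-2-enyl)phenyl]-5-hydroxy-7-methoxy-4H-chromen-4-one | COc1cc(O)c2c(=O)c(-c3cc(CC=C(C)C)c(OCOC)cc3OCOC)coc2c1 | intermediate
19 | 5-hydroxy-3-[2,4-dihydroxy-5-(3-methylbut-2-enyl)phenyl]-7-methoxy-4H-chromen-4-one (isopoegin B) | COc1cc(O)c2c(=O)c(-c3cc(CC=C(C)C)c(O)cc3O)coc2c1 | target

Total step count: 8. Longest linear sequence: 6 steps (steps 1, 2, 3, 5, 7, 8, from 4,6-dibromoresorcinol).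

**Steps most likely to fail**

Step 7. The push–pull C5=C6 bond of 12 may be too weak a dienophile, so the diene could be lost by desilylation or self-condensation before it adds. Attack at C2 instead of C6 would also stop the sequence, as would failure of the cis-disposed H and Br to eliminate, with debromination or retro-Claisen opening of the adduct taking over. The fallback uses known chemistry and brings ring A in preformed as a chromone, joined to ring B at C3. It sets out from boronate 8 and returns to the route at 18. Commercial 1-(2-hydroxy-4,6-dimethoxyphenyl)ethanone is condensed with N,N-dimethylformamide dimethyl acetal (PhMe, 90 °C) to (E)-3-(dimethylamino)-1-(2-hydroxy-4,6-dimethoxyphenyl)prop-2-en-1-one F1. Iodine (CHCl3, rt) cyclises and iodinates this to 3-iodo-5,7-dimethoxy-4H-chromen-4-one F2. BCl3 (CH2Cl2, −10 °C → rt) cleaves only the methyl ether peri to the carbonyl, giving 5-hydroxy-3-iodo-7-methoxy-4H-chromen-4-one F3. Suzuki–Miyaura coupling of F3 with 8 (Pd(PPh3)4, K2CO3, DME/H2O, 70 °C) should then give 18.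

Step 5. Over-arylation to the 3,5-diaryl pyranone, opening of the electron-poor dibromopyranone by aqueous carbonate, and protodeboronation of the ortho-alkoxy boronate could all erode the mono-coupling. The fallback makes the two halogens different, so that selectivity rests on oxidative addition and not on statistics. It sets out from 9 and returns at 12. Bromination of 9 with one equivalent of Br2 (then Et3N) is stopped at 10, which is isolated. ICl (CH2Cl2, 0 °C) followed by Et3N, the same addition–elimination manifold, should give 3-bromo-5-iodo-4H-pyran-4-one F4. Coupling of F4 with one equivalent of 8 at the C–I bond (Pd(PPh3)4, K2CO3, DME/H2O, rt to 40 °C) should deliver 12 with the bromide intact.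

Step 8. Protonation of the prenyl olefin during acetal cleavage could lead to cyclisation of the neighbouring 4'-phenol onto the tertiary cation (a 2,2-dimethylchroman) or to addition of HCl or methanol. The fallback replaces Brønsted-acid solvolysis by silyl transfer under buffered, aprotic conditions. It sets out from 18 and returns at 19. Me3SiOTf (excess) with 2,2'-bipyridyl (MeCN, 0 °C) should exchange both MOM groups for silyl groups and silylate the C5 phenol, giving 7-methoxy-3-[5-(3-methylbut-2-enyl)-2,4-bis(trimethylsilyloxy)phenyl]-5-(trimethylsilyloxy)-4H-chromen-4-one F5. Addition of water (rt) then hydrolyses the three silyl ethers to 19.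

**Further compounds**
F1 | step 7 | (E)-3-(dimethylamino)-1-(2-hydroxy-4,6-dimethoxyphenyl)prop-2-en-1-one | CN(C)/C=C/C(=O)c1c(O)cc(OC)cc1OC
F2 | step 7 | 3-iodo-5,7-dimethoxy-4H-chromen-4-one | COc1cc(OC)c2c(=O)c(I)coc2c1
F3 | step 7 | 5-hydroxy-3-iodo-7-methoxy-4H-chromen-4-one | COc1cc(O)c2c(=O)c(I)coc2c1
F4 | step 5 | 3-bromo-5-iodo-4H-pyran-4-one | O=c1c(Br)cocc1I
F5 | step 8 | 7-methoxy-3-[5-(3-methylbut-2-enyl)-2,4-bis(trimethylsilyloxy)phenyl]-5-(trimethylsilyloxy)-4H-chromen-4-one | COc1cc(O[Si](C)(C)C)c2c(=O)c(-c3cc(CC=C(C)C)c(O[Si](C)(C)C)cc3O[Si](C)(C)C)coc2c1
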